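**Retrosynthetic overview**
- The benzoquinone, the only ring, is made last. Its O=C–C(OMe)=C(OMe)–C=O half is the ring-opened form of dimethyl squarate and its tetrasubstituted C(Me)=C(CH2R) half is a 2-alkyne, so a dimethoxymaleoylcobalt metallacycle and an enyne are joined by alkyne insertion and reductive elimination, which forms both carbonyl–olefin bonds at once.
- Enabling feature: in the six-membered quinone ring C1 and C4 are both carbonyls and C2 and C3 both carry OMe, so the C1–C2–C3–C4 unit is symmetric and either orientation of the alkyne (future C5–Me and C6–chain) gives the same ring.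
- The enyne comes from the C50 allylic alcohol (bromide, then copper-catalysed propynyl coupling). The C50 chain is cut at C16–C17 (allylic sulfone alkylation, then desulfonylation) into a C30 sulfone and a C20 bromide.
- Both halves come from one ω-bromo geranylgeranyl silyl ether (terminal SeO2 oxidation of geranylgeraniol). The C30 half is made from it by copper-catalysed coupling with the Grignard reagent of (R)-citronellyl bromide, which supplies the only stereocentre.
- Ring order: five-membered cobaltacycle (temporary), then the six-membered quinone ring.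

Key step: step 13

Remark: the two cobalt complexes are written as trivalent cobalt with neutral dimethylglyoxime and with dative bonds shown charge-separated; the citronellyl carbon keeps its spatial arrangement throughout, and its descriptor changes from R to S only because the CIP priorities change once the chain is attached.

Step 1
Reactants: 1 (2E,6E,10E)-geranylgeraniol
Product: 2 geranylgeranyl TBDPS ether
Conditions: TBDPSCl, imidazole, DMF, 0 °C → rt
Reagents that add atoms: tert-butyl(chloro)diphenylsilane (TBDPSCl), CC(C)(C)[Si](Cl)(c1ccccc1)c1ccccc1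
Why: Standard silyl ether protection of a primary allylic alcohol; the TBDPS group should survive the oxidation, organometallic, carbanion and hydride steps that follow, and no olefin is touched.

Step 2
Reactants: 2 geranylgeranyl TBDPS ether
Product: 3 ω-hydroxy geranylgeranyl TBDPS ether
Conditions: SeO2 (0.1 equiv), t-BuOOH (70% aq.), salicylic acid (0.1 equiv), CH2Cl2, 0 °C → rt; stopped at partial conversion, 2 recycled
Reagents that add atoms: tert-butyl hydroperoxide, CC(C)(C)OO (terminal oxidant); selenium dioxide, O=[Se]=O (catalytic oxygen carrier)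
Why: Catalytic SeO2 allylic oxidation (ene reaction, then [2,3]-sigmatropic shift) should attack the most accessible terminal isopropylidene group and, by the known E rule, hydroxylate the methyl trans to the chain, which sets the E geometry of the new allylic alcohol.

Step 3
Reactants: 3 ω-hydroxy geranylgeranyl TBDPS ether
Product: 4 ω-bromo geranylgeranyl TBDPS ether
Conditions: CBr4, PPh3, CH2Cl2, 0 °C
Reagents that add atoms: carbon tetrabromide, BrC(Br)(Br)Br
Why: Appel bromination of a primary allylic alcohol proceeds by SN2 displacement of the oxyphosphonium group under neutral conditions, so the silyl ether and the E olefin should be kept.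

Step 4
Reactants: 4 ω-bromo geranylgeranyl TBDPS ether; 5 (R)-citronellyl bromide
Product: 7 C30 TBDPS ether, via (R)-citronellylmagnesium bromide 6 (not isolated)
Conditions: 5, Mg, THF, rt → 40 °C; then 4, Li2CuCl4 (3 mol %), THF, −78 → 0 °C
Reagents that add atoms: none
Why: Kochi-type copper-catalysed cross-coupling of a primary alkyl Grignard reagent with a primary allylic bromide should, with Li2CuCl4 at low temperature, occur at the α-carbon with retention of the E olefin; the stereocentre is carried unchanged from 5.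

Step 5
Reactants: 7 C30 TBDPS ether
Product: 8 C30 allylic alcohol
Conditions: TBAF, THF, 0 °C → rt
Reagents that add atoms: none
Why: Fluoride-induced desilylation is selective for the Si–O bond and leaves the five olefins and the stereocentre alone.

Step 6
Reactants: 8 C30 allylic alcohol
Product: 10 C30 allylic p-tolyl sulfone, via C30 allylic bromide 9 (not isolated)
Conditions: PBr3 (0.4 equiv), Et2O, −10 °C, crude bromide used at once; then TolSO2Na, DMF, rt
Reagents that add atoms: sodium p-toluenesulfinate, Cc1ccc(cc1)S(=O)[O-].[Na+] (PBr3, BrP(Br)Br, supplies only the bromine of intermediate 9)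
Why: Bromination of the primary allylic alcohol followed by S-alkylation of the soft sulfinate anion (SN2) is the standard entry to E-polyprenyl sulfones and should keep the 2E geometry.

Step 7
Reactants: 10 C30 allylic p-tolyl sulfone; 4 ω-bromo geranylgeranyl TBDPS ether
Product: 12 C50 sulfone TBDPS ether, via lithiated sulfone 11 (not isolated)
Conditions: n-BuLi, THF/DMPU, −78 °C; then 4, −78 → −20 °C
Reagents that add atoms: none
Why: Alkylation of an α-sulfonyl allylic carbanion with a primary allylic bromide (the coupling step of Julia-type polyprenyl chain assembly) should occur at the sulfone carbon by SN2, so both flanking E olefins stay intact; the new sulfone-bearing centre forms without control and is removed in step 8.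

Step 8
Reactants: 12 C50 sulfone TBDPS ether
Product: 13 C50 TBDPS ether
Conditions: PdCl2(dppp) (5 mol %), LiBHEt3, THF, 0 °C
Reagents that add atoms: none
Why: Palladium-catalysed reductive desulfonylation of an allylic sulfone: zerovalent palladium ionises the sulfone to a π-allyl complex and hydride is delivered to the less substituted terminus, which should keep the position and E geometry of the trisubstituted olefin.

Step 9
Reactants: 13 C50 TBDPS ether
Product: 14 C50 allylic alcohol
Conditions: TBAF, THF, 0 °C → rt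
Reagents that add atoms: none
Why: Fluoride-induced desilylation frees the primary allylic alcohol without touching the nine olefins.

Step 10
Reactants: 14 C50 allylic alcohol
Product: 16 C53 1,4-enyne, via C50 allylic bromide 15 (not isolated)
Conditions: PBr3 (0.4 equiv), Et2O, −10 °C, crude bromide used at once; then CH3C≡CMgBr, CuI (10 mol %), THF, 0 °C → rt
Reagents that add atoms: 1-propynylmagnesium bromide, CC#C[Mg]Br (PBr3, BrP(Br)Br, supplies only the bromine of intermediate 15)
Why: Copper-catalysed SN2 coupling of an alkynyl Grignard reagent with a primary allylic bromide gives the skipped enyne; attack at the primary carbon should be favoured because the SN2′ path would create a quaternary carbon.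

Step 11
Reactants: 17 dimethyl squarate
Product: 18 chlorobis(triphenylphosphine)(dimethoxymaleoyl)cobalt
Conditions: CoCl(PPh3)3, benzene, rt, argon
Reagents that add atoms: chlorotris(triphenylphosphine)cobalt, Cl[Co-3]([P+](c1ccccc1)(c1ccccc1)c1ccccc1)([P+](c1ccccc1)(c1ccccc1)c1ccccc1)[P+](c1ccccc1)(c1ccccc1)c1ccccc1
Why: Oxidative addition of monovalent cobalt into the strained acyl–acyl bond of a cyclobutenedione gives the five-membered maleoyl metallacycle of trivalent cobalt, the known entry to maleoyl- and phthaloylcobalt complexes.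

Step 12
Reactants: 18 chlorobis(triphenylphosphine)(dimethoxymaleoyl)cobalt
Product: 19 chloro(dimethylglyoxime)(pyridine)(dimethoxymaleoyl)cobalt
Conditions: dimethylglyoxime, pyridine, rt
Reagents that add atoms: dimethylglyoxime, CC(=NO)C(C)=NO; pyridine, c1ccncc1
Why: Ligand exchange at trivalent cobalt, in which the chelating dioxime and pyridine displace both phosphines, should give an air-stable octahedral complex that inserts alkynes under much milder conditions than 18.

Step 13
Reactants: 16 C53 1,4-enyne; 19 chloro(dimethylglyoxime)(pyridine)(dimethoxymaleoyl)cobalt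
Product: 20 target quinone
Conditions: 19 (1.5 equiv), CoCl2·6H2O (0.2 equiv), ClCH2CH2Cl, 75 °C, argon, dark
Reagents that add atoms: none
Why: Loss of a ligand from the octahedral trivalent cobalt of 19, assisted by the mild Lewis acid, lets the alkyne of 16 coordinate and insert into one Co–acyl bond to give a seven-membered cobaltacycle, from which C–C reductive elimination forms the second acyl–vinyl bond and releases the quinone and monovalent cobalt, so both bonds between the carbonyl carbons and the methyl- and chain-bearing carbons are made in one operation. The closest known reaction type is the annulation of maleoyl- and phthaloylcobalt complexes with alkynes to benzo- and naphthoquinones. The six-membered carbocycle is closed by a formal [4+2] annulation at the metal (insertion into a five-membered metallacycle, then reductive elimination), not by a pericyclic process. No stereocentre is created, and the remote methyl-bearing centre and the eight E olefins are not engaged. The step needs chemoselectivity for the single alkyne over nine trisubstituted olefins, which should be secured because such olefins do not insert into the cobalt–acyl bond, and it needs no regiocontrol because the dimethoxymaleoyl unit is symmetric. That symmetry also allows the mild CoCl2·6H2O promoter in place of strong Lewis acids that would cyclise the polyene.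

**Compound list**
1 | (2E,6E,10E)-3,7,11,15-tetramethylhexadeca-2,6,10,14-tetraen-1-ol (geranylgeraniol) | OC/C=C(\C)CC/C=C(\C)CC/C=C(\C)CCC=C(C)C | starting material
2 | tert-butyl(diphenyl){[(2E,6E,10E)-3,7,11,15-tetramethylhexadeca-2,6,10,14-tetraen-1-yl]oxy}silane | CC(C)(C)[Si](c1ccccc1)(c1ccccc1)OC/C=C(\C)CC/C=C(\C)CC/C=C(\C)CCC=C(C)C | intermediate
3 | (2E,6E,10E,14E)-16-[(tert-butyldiphenylsilyl)oxy]-2,6,10,14-tetramethylhexadeca-2,6,10,14-tetraen-1-ol | CC(C)(C)[Si](c1ccccc1)(c1ccccc1)OC/C=C(\C)CC/C=C(\C)CC/C=C(\C)CC/C=C(\C)CO | intermediate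
4 | {[(2E,6E,10E,14E)-16-bromo-3,7,11,15-tetramethylhexadeca-2,6,10,14-tetraen-1-yl]oxy}(tert-butyl)diphenylsilane | CC(C)(C)[Si](c1ccccc1)(c1ccccc1)OC/C=C(\C)CC/C=C(\C)CC/C=C(\C)CC/C=C(\C)CBr | intermediate
5 | (R)-citronellyl bromide, (6R)-8-bromo-2,6-dimethyloct-2-ene | BrCC[C@H](C)CCC=C(C)C | starting material
6 | (R)-citronellylmagnesium bromide (not isolated) | Br[Mg]CC[C@H](C)CCC=C(C)C | intermediate
7 | tert-butyl{[(2E,6E,10E,14E,19S)-3,7,11,15,19,23-hexamethyltetracosa-2,6,10,14,22-pentaen-1-yl]oxy}diphenylsilane | CC(C)(C)[Si](c1ccccc1)(c1ccccc1)OC/C=C(\C)CC/C=C(\C)CC/C=C(\C)CC/C=C(\C)CCC[C@H](C)CCC=C(C)C | intermediate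
8 | (2E,6E,10E,14E,19S)-3,7,11,15,19,23-hexamethyltetracosa-2,6,10,14,22-pentaen-1-ol | OC/C=C(\C)CC/C=C(\C)CC/C=C(\C)CC/C=C(\C)CCC[C@H](C)CCC=C(C)C | intermediate
9 | (2E,6E,10E,14E,19S)-1-bromo-3,7,11,15,19,23-hexamethyltetracosa-2,6,10,14,22-pentaene (not isolated) | BrC/C=C(\C)CC/C=C(\C)CC/C=C(\C)CC/C=C(\C)CCC[C@H](C)CCC=C(C)C | intermediate
10 | 1-methyl-4-{[(2E,6E,10E,14E,19S)-3,7,11,15,19,23-hexamethyltetracosa-2,6,10,14,22-pentaen-1-yl]sulfonyl}benzene | Cc1ccc(cc1)S(=O)(=O)C/C=C(\C)CC/C=C(\C)CC/C=C(\C)CC/C=C(\C)CCC[C@H](C)CCC=C(C)C | intermediate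
11 | 1-lithio derivative of sulfone 10, lithium on the sulfone-bearing carbon (not isolated) | [Li]C(/C=C(\C)CC/C=C(\C)CC/C=C(\C)CC/C=C(\C)CCC[C@H](C)CCC=C(C)C)S(=O)(=O)c1ccc(C)cc1 | intermediate
12 | TBDPS ether of (2E,6E,10E,14E,18E,22E,26E,30E,35S)-3,7,11,15,19,23,27,31,35,39-decamethyl-17-(4-methylbenzenesulfonyl)tetraconta-2,6,10,14,18,22,26,30,38-nonaen-1-ol, both C17 epimers | CC(C)(C)[Si](c1ccccc1)(c1ccccc1)OC/C=C(\C)CC/C=C(\C)CC/C=C(\C)CC/C=C(\C)CC(/C=C(\C)CC/C=C(\C)CC/C=C(\C)CC/C=C(\C)CCC[C@H](C)CCC=C(C)C)S(=O)(=O)c1ccc(C)cc1 | intermediate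
13 | tert-butyl{[(2E,6E,10E,14E,18E,22E,26E,30E,35S)-3,7,11,15,19,23,27,31,35,39-decamethyltetraconta-2,6,10,14,18,22,26,30,38-nonaen-1-yl]oxy}diphenylsilane | CC(C)(C)[Si](c1ccccc1)(c1ccccc1)OC/C=C(\C)CC/C=C(\C)CC/C=C(\C)CC/C=C(\C)CC/C=C(\C)CC/C=C(\C)CC/C=C(\C)CC/C=C(\C)CCC[C@H](C)CCC=C(C)C | intermediate
14 | (2E,6E,10E,14E,18E,22E,26E,30E,35S)-3,7,11,15,19,23,27,31,35,39-decamethyltetraconta-2,6,10,14,18,22,26,30,38-nonaen-1-ol | OC/C=C(\C)CC/C=C(\C)CC/C=C(\C)CC/C=C(\C)CC/C=C(\C)CC/C=C(\C)CC/C=C(\C)CC/C=C(\C)CCC[C@H](C)CCC=C(C)C | intermediate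
15 | (2E,6E,10E,14E,18E,22E,26E,30E,35S)-1-bromo-3,7,11,15,19,23,27,31,35,39-decamethyltetraconta-2,6,10,14,18,22,26,30,38-nonaene (not isolated) | BrC/C=C(\C)CC/C=C(\C)CC/C=C(\C)CC/C=C(\C)CC/C=C(\C)CC/C=C(\C)CC/C=C(\C)CC/C=C(\C)CCC[C@H](C)CCC=C(C)C | intermediate
16 | (5E,9E,13E,17E,21E,25E,29E,33E,38S)-6,10,14,18,22,26,30,34,38,42-decamethyltritetraconta-5,9,13,17,21,25,29,33,41-nonaen-2-yne | CC#CC/C=C(\C)CC/C=C(\C)CC/C=C(\C)CC/C=C(\C)CC/C=C(\C)CC/C=C(\C)CC/C=C(\C)CC/C=C(\C)CCC[C@H](C)CCC=C(C)C | intermediate
17 | dimethyl squarate, 3,4-dimethoxycyclobut-3-ene-1,2-dione | COC1=C(OC)C(=O)C1=O | starting material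
18 | 1-chloro-3,4-dimethoxy-1,1-bis(triphenylphosphine)-1-cobaltacyclopent-3-ene-2,5-dione (trivalent cobalt) | COC1=C(OC)C(=O)[Co-2](Cl)([P+](c2ccccc2)(c2ccccc2)c2ccccc2)([P+](c2ccccc2)(c2ccccc2)c2ccccc2)C1=O | intermediate
19 | 1-chloro-1-(dimethylglyoxime-N,N′)-3,4-dimethoxy-1-(pyridine)-1-cobaltacyclopent-3-ene-2,5-dione (trivalent cobalt, octahedral) | COC1=C(OC)C(=O)[Co-3]2(Cl)([n+]3ccccc3)([N+](O)=C(C)C(C)=[N+]2O)C1=O | intermediate
20 | 2,3-dimethoxy-5-methyl-6-[(2E,6E,10E,14E,18E,22E,26E,30E,35S)-3,7,11,15,19,23,27,31,35,39-decamethyltetraconta-2,6,10,14,18,22,26,30,38-nonaen-1-yl]cyclohexa-2,5-diene-1,4-dione | COC1=C(OC)C(=O)C(C/C=C(\C)CC/C=C(\C)CC/C=C(\C)CC/C=C(\C)CC/C=C(\C)CC/C=C(\C)CC/C=C(\C)CC/C=C(\C)CCC[C@H](C)CCC=C(C)C)=C(C)C1=O | target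

**Totals**
Total step count: 13. Longest linear sequence: 11 steps (steps 1–10 and 13, from 1); the cobalt branch (steps 11–12) joins at step 13.

**Steps most likely to fail**

Step 13 (annulation). The alkyne insertion may be slow with the bulky skipped enyne, the 1,4-enyne may isomerise at the metal, or the Lewis acid may start cationic cyclisation of the polyene. The fallback gives up ring construction and attaches the chain to a preformed arene; it sets out from bromide 15 (made from 14 as in step 10) and comes back at 20. Commercial 2,3,4,5-tetramethoxytoluene (COc1cc(C)c(OC)c(OC)c1OC) would be brominated (NBS, CH3CN, rt) at its only free ring position to 1-bromo-2,3,4,5-tetramethoxy-6-methylbenzene F1. Mg in THF would convert this into 2,3,4,5-tetramethoxy-6-methylphenylmagnesium bromide F2, and CuBr·SMe2-catalysed coupling with 15 (THF, −20 → 0 °C) should give the polyprenyl tetramethoxytoluene F3. Oxidative demethylation of the para-dimethoxy pair with (NH4)2Ce(NO3)6 in CH3CN/H2O at 0 °C should then give 20.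

Step 11 (cobalt insertion). Oxidative addition into the electron-rich, vinylogous-ester C–C bond of the squarate may be sluggish, or the metallacycle may lose CO. The fallback joins the same two building blocks by polar chemistry and a thermal ring expansion; it sets out from 16 and 17 and comes back at 20.
- syn-Hydrozirconation of 16 (Cp2Zr(H)Cl, THF, rt) should give the alkenylzirconocene chloride F4, with zirconium on the methyl-bearing carbon; the minor regioisomer leads to the same quinone.
- Iodinolysis (I2, 0 °C) would give the (E)-2-iodoalkene F5, and t-BuLi (2 equiv, Et2O, −78 °C) the alkenyllithium F6.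
- 1,2-Addition of F6 to 17 (THF, −78 °C) should give the 4-alkenyl-4-hydroxy-2,3-dimethoxycyclobutenone F7 (both epimers at the carbinol carbon).
- Heating F7 in toluene at 110 °C (4π ring opening to a dienylketene, 6π ring closure, tautomerisation) should give the hydroquinone F8, which Ag2O in Et2O oxidises to 20.

Step 4 (Grignard coupling). Attack at the γ-carbon (SN2′), homocoupling of the Grignard reagent, or erosion of the E geometry may occur. The fallback replaces the copper coupling by sulfone alkylation; it sets out from 5 and 4 and comes back at 7. Bromide 5 and TolSO2Na (DMF, 60 °C) would give (R)-citronellyl p-tolyl sulfone F9. n-BuLi (THF/DMPU, −78 °C) would give its α-lithio derivative F10, which should be alkylated by 4 to the C30 sulfone TBDPS ether F11 (both epimers at the sulfone carbon). Reductive desulfonylation with sodium amalgam (Na/Hg), Na2HPO4, MeOH/THF at −20 °C should give 7.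

**Further compounds**
F1 | step 13 | 1-bromo-2,3,4,5-tetramethoxy-6-methylbenzene | COc1c(Br)c(C)c(OC)c(OC)c1OC
F2 | step 13 | 2,3,4,5-tetramethoxy-6-methylphenylmagnesium bromide | COc1c([Mg]Br)c(C)c(OC)c(OC)c1OC
F3 | step 13 | 1,2,3,4-tetramethoxy-5-methyl-6-[(2E,6E,10E,14E,18E,22E,26E,30E,35S)-3,7,11,15,19,23,27,31,35,39-decamethyltetraconta-2,6,10,14,18,22,26,30,38-nonaen-1-yl]benzene | COc1c(C/C=C(\C)CC/C=C(\C)CC/C=C(\C)CC/C=C(\C)CC/C=C(\C)CC/C=C(\C)CC/C=C(\C)CC/C=C(\C)CCC[C@H](C)CCC=C(C)C)c(C)c(OC)c(OC)c1OC
F4 | step 11 | alkenylzirconocene chloride from syn-addition of H–Zr to the triple bond of 16, zirconium on the methyl-bearing carbon | C/C(=C\C/C=C(\C)CC/C=C(\C)CC/C=C(\C)CC/C=C(\C)CC/C=C(\C)CC/C=C(\C)CC/C=C(\C)CC/C=C(\C)CCC[C@H](C)CCC=C(C)C)[Zr](Cl)(C1C=CC=C1)C1C=CC=C1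
F5 | step 11 | (2E)-2-iodoalkene from 16, iodine on the methyl-bearing carbon, all other olefins E, remote centre S | C/C(I)=C\C/C=C(\C)CC/C=C(\C)CC/C=C(\C)CC/C=C(\C)CC/C=C(\C)CC/C=C(\C)CC/C=C(\C)CC/C=C(\C)CCC[C@H](C)CCC=C(C)C
F6 | step 11 | alkenyllithium from F5, lithium in place of iodine with retention | C/C([Li])=C\C/C=C(\C)CC/C=C(\C)CC/C=C(\C)CC/C=C(\C)CC/C=C(\C)CC/C=C(\C)CC/C=C(\C)CC/C=C(\C)CCC[C@H](C)CCC=C(C)C
F7 | step 11 | 4-hydroxy-2,3-dimethoxy-4-alkenylcyclobut-2-en-1-one, alkenyl group as in F6, both epimers at C4 | C/C(=C\C/C=C(\C)CC/C=C(\C)CC/C=C(\C)CC/C=C(\C)CC/C=C(\C)CC/C=C(\C)CC/C=C(\C)CC/C=C(\C)CCC[C@H](C)CCC=C(C)C)C1(O)C(OC)=C(OC)C1=O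
F8 | step 11 | 2,3-dimethoxy-5-methyl-6-[(2E,6E,10E,14E,18E,22E,26E,30E,35S)-3,7,11,15,19,23,27,31,35,39-decamethyltetraconta-2,6,10,14,18,22,26,30,38-nonaen-1-yl]benzene-1,4-diol | COc1c(OC)c(O)c(C/C=C(\C)CC/C=C(\C)CC/C=C(\C)CC/C=C(\C)CC/C=C(\C)CC/C=C(\C)CC/C=C(\C)CC/C=C(\C)CCC[C@H](C)CCC=C(C)C)c(C)c1O
F9 | step 4 | (R)-citronellyl p-tolyl sulfone, 1-{[(3R)-3,7-dimethyloct-6-en-1-yl]sulfonyl}-4-methylbenzene | Cc1ccc(cc1)S(=O)(=O)CC[C@H](C)CCC=C(C)C
F10 | step 4 | α-lithio derivative of F9, lithium on the sulfone-bearing carbon | [Li]C(C[C@H](C)CCC=C(C)C)S(=O)(=O)c1ccc(C)cc1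
F11 | step 4 | TBDPS ether 7 bearing a p-tolylsulfonyl group on C17, both C17 epimers, methyl-bearing centre as in 5 | CC(C)(C)[Si](c1ccccc1)(c1ccccc1)OC/C=C(\C)CC/C=C(\C)CC/C=C(\C)CC/C=C(\C)CC(C[C@H](C)CCC=C(C)C)S(=O)(=O)c1ccc(C)cc1
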